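## Retrosynthetic overview

1. Excoecarin R1 is cut at the C-3(upper half)–O–C-15(lower half) ester; both halves come from one monomer, the 2-methyl ester 3-acid of 2,3-seco-ent-13-epi-manoyl oxide.
2. The lower half is made from the monomer by vinyl → aldehyde → chelation-controlled hydroxymethylation, which sets C-14.
3. Ring C of the monomer is closed last (C-8–O bond) by a photochemical cobalt-hydride Markovnikov hydroalkoxylation of an 8(17)-methylene by the C-13 hydroxyl.
4. Ring B with the C-4 carboxyl is unmasked from a verbenone-derived cyclobutyl ketone by an electroreductive ring-opening carboxylation (C-3–C-4 bond, new method).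
5. The bicyclic ketone comes from (−)-verbenone (C-5, which controls C-10) by Mukaiyama–Michael addition and alkylation with a C-11–C-16 iodide from (R)-linalool (C-13). Ring order: ring B (from verbenone), then ring C.

Assumption: positions are cited with labdane numbering (C-1 to C-20) in each half; (1S,5S)-(−)-verbenone and (R)-(−)-linalool are taken as purchasable in high enantiomeric purity. The route is a paper proposal and has not been run.

## Route

Step 1
Reactants: 1 (R)-(−)-linalool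
Product: 3 (5R)-5-ethenyl-5-methyloxolan-2-ol (both anomers), via (4R)-4-hydroxy-4-methylhex-5-enal 2 (not isolated)
Conditions: O3 (1.0 equiv), CH2Cl2/MeOH 9:1, −78 °C; then Me2S, −78 °C → rt
Reagents that add atoms: ozone, [O-][O+]=O
Why: Chemoselective ozonolysis of the electron-rich trisubstituted alkene (the vinyl group reacts much more slowly) with reductive work-up gives the γ-hydroxy aldehyde, which closes to the lactol without touching the purchased C-13 centre.

Step 2
Reactants: 3 (5R)-5-ethenyl-5-methyloxolan-2-ol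
Product: 4 (3R)-5-iodo-3-methylpent-1-en-3-yl formate
Conditions: PhI(OAc)2 (1.1 equiv), I2 (1.0 equiv), CH2Cl2, visible light (tungsten lamps), 25 °C
Reagents that add atoms: iodine, II
Why: Suárez alkoxy-radical fragmentation: photolysis of the lactol hypoiodite gives the anomeric alkoxy radical, β-scission excises the anomeric carbon as a formate, and the primary radical is iodinated, leaving the C-11 to C-16 unit with C-13 intact.

Step 3
Reactants: 4 (3R)-5-iodo-3-methylpent-1-en-3-yl formate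
Product: 6 [(3R)-5-iodo-3-methylpent-1-en-3-yl]oxy(trimethyl)silane, via (3R)-5-iodo-3-methylpent-1-en-3-ol 5 (not isolated)
Conditions: K2CO3 (0.1 equiv), MeOH, 0 °C; concentrate; then 1-(trimethylsilyl)imidazole, CH2Cl2, 25 °C
Reagents that add atoms: 1-(trimethylsilyl)imidazole, C[Si](C)(C)n1ccnc1
Why: Base-catalysed transesterification removes the formate and silylation of the tertiary alcohol gives an electrophile that tolerates enolates and electrolysis; no stereocentre is involved.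

Step 4
Reactants: 7 (1S,5S)-(−)-verbenone; 8 1-(tert-butyldimethylsilyloxy)-1-methoxyethene
Product: 10 methyl 2-[(1S,2R,5S)-2,6,6-trimethyl-4-oxobicyclo[3.1.1]heptan-2-yl]acetate, via tert-butyldimethylsilyl enol ether 9 (not isolated)
Conditions: Tf2NH (3 mol %), CH2Cl2, −78 °C; then 1 M HCl, THF, 0 °C
Reagents that add atoms: none
Why: Mukaiyama–Michael addition to the β,β-disubstituted enone occurs on the face opposite the gem-dimethyl bridge (as cuprates do on verbenone), so the purchased C-5 centre sets quaternary C-10 with methyl cis and the acetate arm trans to the future C-4 carbon.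

Step 5
Reactants: 10 methyl 2-[(1S,2R,5S)-2,6,6-trimethyl-4-oxobicyclo[3.1.1]heptan-2-yl]acetate; 6 [(3R)-5-iodo-3-methylpent-1-en-3-yl]oxy(trimethyl)silane
Product: 12 methyl 2-[(1R,2R,3R,5S)-2,6,6-trimethyl-3-[(3R)-3-methyl-3-(trimethylsilyloxy)pent-4-en-1-yl]-4-oxobicyclo[3.1.1]heptan-2-yl]acetate, via lithium enolate 11 (not isolated)
Conditions: LiN(i-Pr)2 (1.05 equiv), THF, −78 °C; then 6 (1.3 equiv), HMPA, −78 → 0 °C
Reagents that add atoms: none
Why: Regiospecific enolate alkylation (the bridgehead α-carbon cannot enolise, so only C-9 reacts) forms the C-9–C-11 bond anti to the gem-dimethyl bridge; this C-9 configuration is the wrong one and is corrected by equilibration in step 7.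

Step 6
Reactants: 12 methyl 2-[(1R,2R,3R,5S)-2,6,6-trimethyl-3-[(3R)-3-methyl-3-(trimethylsilyloxy)pent-4-en-1-yl]-4-oxobicyclo[3.1.1]heptan-2-yl]acetate
Product: 14 2-[(1S,2R,3R)-3-[(3R)-3-hydroxy-3-methylpent-4-en-1-yl]-2-(2-methoxy-2-oxoethyl)-2-methyl-4-oxocyclohexyl]-2-methylpropanoic acid, via trimethylsilyl ether keto acid 13 (not isolated)
Conditions: undivided cell, Mg anode, glassy-carbon cathode, n-Bu4NBr (0.1 M), DMF, CO2 (1 atm), 10 mA cm−2, 2.5 F mol−1, 0 °C; then 1 M HCl, THF, 0 °C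
Reagents that add atoms: carbon dioxide, O=C=O
Why: Proposed new method: electroreductive ring-opening carboxylation of an unactivated cyclobutyl ketone, in which cathodic one-electron reduction (assisted by magnesium ions from the anode) gives a ketyl whose strained bond to the CMe2 bridge undergoes β-scission to a magnesium enolate and a tertiary radical that is reduced further (or couples with the CO2 radical anion) and trapped by CO2 as the quaternary C-4 carboxylate, while acid work-up protonates the enolate and removes the silyl ether; the closest known reactions are the electroreductive ring-opening carboxylation of aryl cyclopropanes and cyclobutanes with CO2, Mg-anode electrocarboxylation of ketones, and SmI2 or Li/NH3 ketyl fragmentation of cyclobutyl ketones, and no stereocentre is touched.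

Step 7
Reactants: 14 2-[(1S,2R,3R)-3-[(3R)-3-hydroxy-3-methylpent-4-en-1-yl]-2-(2-methoxy-2-oxoethyl)-2-methyl-4-oxocyclohexyl]-2-methylpropanoic acid
Product: 16 2-[(1S,2S,3R)-3-[(3R)-3-hydroxy-3-methylpent-4-en-1-yl]-2-(2-methoxy-2-oxoethyl)-2-methyl-4-methylidenecyclohexyl]-2-methylpropanoic acid, via C-9 epimerised keto acid 15 (not isolated)
Conditions: Ph3PCH3Br (5 equiv), KOt-Bu (5.2 equiv), THF, 0 → 65 °C; then aq. citric acid
Reagents that add atoms: methyltriphenylphosphonium bromide, C[P+](c1ccccc1)(c1ccccc1)c1ccccc1.[Br-]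
Why: Under the basic conditions the ketone α-centre C-9 equilibrates to the more stable equatorial side chain (cis to the C-10 methyl, as in 8-oxolabdanes) and Wittig methylenation then installs C-17 as an exocyclic methylene; excess ylide only deprotonates the acid and the alcohol.

Step 8
Reactants: 16 2-[(1S,2S,3R)-3-[(3R)-3-hydroxy-3-methylpent-4-en-1-yl]-2-(2-methoxy-2-oxoethyl)-2-methyl-4-methylidenecyclohexyl]-2-methylpropanoic acid
Product: 17 2-[(2R,4aS,5R,6S,8aS)-2-ethenyl-5-(2-methoxy-2-oxoethyl)-2,5,8a-trimethyl-octahydro-2H-chromen-6-yl]-2-methylpropanoic acid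
Conditions: Co(salen) (C16H14CoN2O2, 5 mol %), 10-phenylphenothiazine (5 mol %), 2,4,6-trimethylpyridinium triflate (20 mol %), CH2Cl2, 440 nm LEDs, 25 °C
Reagents that add atoms: none
Why: Photochemical cobalt-hydride hydrogen-atom transfer with radical–polar crossover (Markovnikov hydroalkoxylation) adds H to the exocyclic CH2 (1,1-disubstituted alkene before vinyl) and the C-13 hydroxyl captures the tertiary C-8 alkylcobalt/cation from the equatorial face anti to the axial C-10 methyl, closing ring C trans-fused with C-17 axial as in manool → manoyl oxide cyclisations.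

Step 9
Reactants: 17 2-[(2R,4aS,5R,6S,8aS)-2-ethenyl-5-(2-methoxy-2-oxoethyl)-2,5,8a-trimethyl-octahydro-2H-chromen-6-yl]-2-methylpropanoic acid
Product: 18 methyl 2-[(2R,4aS,5R,6S,8aS)-2-ethenyl-5-(2-methoxy-2-oxoethyl)-2,5,8a-trimethyl-octahydro-2H-chromen-6-yl]-2-methylpropanoate
Conditions: Me3SiCHN2 (1.5 equiv), toluene/MeOH 4:1, 0 °C
Reagents that add atoms: trimethylsilyldiazomethane, C[Si](C)(C)C=[N+]=[N-]
Why: O-Methylation of the carboxylate (insensitive to the hindrance of the acid) masks C-3 of the future lower half; no stereocentre is involved.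

Step 10
Reactants: 18 methyl 2-[(2R,4aS,5R,6S,8aS)-2-ethenyl-5-(2-methoxy-2-oxoethyl)-2,5,8a-trimethyl-octahydro-2H-chromen-6-yl]-2-methylpropanoate
Product: 19 methyl 2-[(2R,4aS,5R,6S,8aS)-2-formyl-5-(2-methoxy-2-oxoethyl)-2,5,8a-trimethyl-octahydro-2H-chromen-6-yl]-2-methylpropanoate
Conditions: O3, CH2Cl2/MeOH, −78 °C; then Me2S
Reagents that add atoms: ozone, [O-][O+]=O
Why: Ozonolysis with reductive work-up cleaves the only alkene to a non-enolisable α-alkoxy aldehyde, leaving C-13 unchanged.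

Step 11
Reactants: 19 methyl 2-[(2R,4aS,5R,6S,8aS)-2-formyl-5-(2-methoxy-2-oxoethyl)-2,5,8a-trimethyl-octahydro-2H-chromen-6-yl]-2-methylpropanoate
Product: 21 methyl 2-[(2R,4aS,5R,6S,8aS)-2-[(1R)-1,2-dihydroxyethyl]-5-(2-methoxy-2-oxoethyl)-2,5,8a-trimethyl-octahydro-2H-chromen-6-yl]-2-methylpropanoate, via silyl carbinol 20 (not isolated)
Conditions: MgBr2·OEt2 (2 equiv), CH2Cl2, −78 °C; (i-PrO)Me2SiCH2MgCl (1.5 equiv, Et2O), −78 °C; then KHCO3, 30% H2O2, THF/MeOH, 25 °C
Reagents that add atoms: (isopropoxydimethylsilyl)methylmagnesium chloride, CC(C)O[Si](C)(C)C[Mg]Cl; hydrogen peroxide, OO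
Why: Chelation-controlled (Cram chelate) Grignard addition of Tamao's hydroxymethyl equivalent, with magnesium bridging the aldehyde and ring oxygens and the face over ring C blocked by the syn-axial C-17 methyl, gives the 14S carbinol, and Tamao–Fleming oxidation of the C–Si bond reveals the diol.

Step 12
Reactants: 17 2-[(2R,4aS,5R,6S,8aS)-2-ethenyl-5-(2-methoxy-2-oxoethyl)-2,5,8a-trimethyl-octahydro-2H-chromen-6-yl]-2-methylpropanoic acid; 21 methyl 2-[(2R,4aS,5R,6S,8aS)-2-[(1R)-1,2-dihydroxyethyl]-5-(2-methoxy-2-oxoethyl)-2,5,8a-trimethyl-octahydro-2H-chromen-6-yl]-2-methylpropanoate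
Product: 23 excoecarin R1 trimethyl ester, via acid chloride 22 (not isolated)
Conditions: 17 (1.2 equiv), 1-chloro-N,N,2-trimethylprop-1-en-1-amine (1.3 equiv), CH2Cl2, 0 → 25 °C; then 21, pyridine, DMAP (0.2 equiv), 40 °C
Reagents that add atoms: none
Why: Neutral acid-chloride formation and DMAP-catalysed acylation join the halves, the very hindered acyl chloride reacting only with the primary C-15 hydroxyl and not the neopentylic C-14 hydroxyl; no stereocentre is touched.

Step 13
Reactants: 23 excoecarin R1 trimethyl ester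
Product: 24 excoecarin R1
Conditions: LiI (15 equiv), EtOAc, reflux, dark; then cold 0.5 M HCl
Reagents that add atoms: none
Why: SN2 O-demethylation by iodide at the three methyl carbons (independent of acyl hindrance) frees the three acids, while the linking ester, whose alkyl carbon is a β-branched CH2, and all stereocentres are untouched.

## Compound list

1 | (R)-(−)-linalool, (3R)-3,7-dimethylocta-1,6-dien-3-ol | C=C[C@@](O)(C)CCC=C(C)C | starting material
2 | (4R)-4-hydroxy-4-methylhex-5-enal | C=C[C@@](O)(C)CCC=O | intermediate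
3 | (5R)-5-ethenyl-5-methyloxolan-2-ol (anomer mixture) | C=C[C@@]1(C)CCC(O)O1 | intermediate
4 | (3R)-5-iodo-3-methylpent-1-en-3-yl formate | C=C[C@@](OC=O)(C)CCI | intermediate
5 | (3R)-5-iodo-3-methylpent-1-en-3-ol | C=C[C@@](O)(C)CCI | intermediate
6 | [(3R)-5-iodo-3-methylpent-1-en-3-yl]oxy(trimethyl)silane | C=C[C@@](O[Si](C)(C)C)(C)CCI | intermediate
7 | (1S,5S)-(−)-verbenone, (1S,5S)-4,6,6-trimethylbicyclo[3.1.1]hept-3-en-2-one | CC1=CC(=O)[C@H]2C[C@@H]1C2(C)C | starting material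
8 | 1-(tert-butyldimethylsilyloxy)-1-methoxyethene | C=C(OC)O[Si](C)(C)C(C)(C)C | starting material
9 | methyl 2-[(1R,2R,5S)-4-(tert-butyldimethylsilyloxy)-2,6,6-trimethylbicyclo[3.1.1]hept-3-en-2-yl]acetate | COC(=O)C[C@@]1(C)C=C(O[Si](C)(C)C(C)(C)C)[C@H]2C[C@@H]1C2(C)C | intermediate
10 | methyl 2-[(1S,2R,5S)-2,6,6-trimethyl-4-oxobicyclo[3.1.1]heptan-2-yl]acetate | COC(=O)C[C@@]1(C)CC(=O)[C@H]2C[C@@H]1C2(C)C | intermediate
11 | lithium (1S,4R,5R)-4-(2-methoxy-2-oxoethyl)-4,6,6-trimethylbicyclo[3.1.1]hept-2-en-2-olate | [Li+].COC(=O)C[C@@]1(C)C=C([O-])[C@H]2C[C@@H]1C2(C)C | intermediate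
12 | methyl 2-[(1R,2R,3R,5S)-2,6,6-trimethyl-3-[(3R)-3-methyl-3-(trimethylsilyloxy)pent-4-en-1-yl]-4-oxobicyclo[3.1.1]heptan-2-yl]acetate | COC(=O)C[C@@]1(C)[C@@H](CC[C@@](C)(O[Si](C)(C)C)C=C)C(=O)[C@H]2C[C@@H]1C2(C)C | intermediate
13 | 2-[(1S,2R,3R)-2-(2-methoxy-2-oxoethyl)-2-methyl-3-[(3R)-3-methyl-3-(trimethylsilyloxy)pent-4-en-1-yl]-4-oxocyclohexyl]-2-methylpropanoic acid | C=C[C@@](O[Si](C)(C)C)(C)CC[C@@H]1[C@](C)(CC(=O)OC)[C@@H](C(C)(C)C(=O)O)CCC1=O | intermediate
14 | 2-[(1S,2R,3R)-3-[(3R)-3-hydroxy-3-methylpent-4-en-1-yl]-2-(2-methoxy-2-oxoethyl)-2-methyl-4-oxocyclohexyl]-2-methylpropanoic acid (side chain cis to the acetate arm) | C=C[C@@](O)(C)CC[C@@H]1[C@](C)(CC(=O)OC)[C@@H](C(C)(C)C(=O)O)CCC1=O | intermediate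
15 | 2-[(1S,2R,3S)-3-[(3R)-3-hydroxy-3-methylpent-4-en-1-yl]-2-(2-methoxy-2-oxoethyl)-2-methyl-4-oxocyclohexyl]-2-methylpropanoic acid (C-9 epimer of 14, side chain cis to the ring methyl) | C=C[C@@](O)(C)CC[C@H]1[C@](C)(CC(=O)OC)[C@@H](C(C)(C)C(=O)O)CCC1=O | intermediate
16 | 2-[(1S,2S,3R)-3-[(3R)-3-hydroxy-3-methylpent-4-en-1-yl]-2-(2-methoxy-2-oxoethyl)-2-methyl-4-methylidenecyclohexyl]-2-methylpropanoic acid | C=C[C@@](O)(C)CC[C@H]1[C@](C)(CC(=O)OC)[C@@H](C(C)(C)C(=O)O)CCC1=C | intermediate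
17 | 2-[(2R,4aS,5R,6S,8aS)-2-ethenyl-5-(2-methoxy-2-oxoethyl)-2,5,8a-trimethyl-octahydro-2H-chromen-6-yl]-2-methylpropanoic acid | C=C[C@@]1(C)CC[C@H]2[C@](C)(CC(=O)OC)[C@@H](C(C)(C)C(=O)O)CC[C@]2(C)O1 | intermediate
18 | methyl 2-[(2R,4aS,5R,6S,8aS)-2-ethenyl-5-(2-methoxy-2-oxoethyl)-2,5,8a-trimethyl-octahydro-2H-chromen-6-yl]-2-methylpropanoate | C=C[C@@]1(C)CC[C@H]2[C@](C)(CC(=O)OC)[C@@H](C(C)(C)C(=O)OC)CC[C@]2(C)O1 | intermediate
19 | methyl 2-[(2R,4aS,5R,6S,8aS)-2-formyl-5-(2-methoxy-2-oxoethyl)-2,5,8a-trimethyl-octahydro-2H-chromen-6-yl]-2-methylpropanoate | O=C[C@@]1(C)CC[C@H]2[C@](C)(CC(=O)OC)[C@@H](C(C)(C)C(=O)OC)CC[C@]2(C)O1 | intermediate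
20 | methyl 2-[(2R,4aS,5R,6S,8aS)-2-[(1S)-2-[dimethyl(propan-2-yloxy)silyl]-1-hydroxyethyl]-5-(2-methoxy-2-oxoethyl)-2,5,8a-trimethyl-octahydro-2H-chromen-6-yl]-2-methylpropanoate | CC(C)O[Si](C)(C)C[C@@H](O)[C@@]1(C)CC[C@H]2[C@](C)(CC(=O)OC)[C@@H](C(C)(C)C(=O)OC)CC[C@]2(C)O1 | intermediate
21 | methyl 2-[(2R,4aS,5R,6S,8aS)-2-[(1R)-1,2-dihydroxyethyl]-5-(2-methoxy-2-oxoethyl)-2,5,8a-trimethyl-octahydro-2H-chromen-6-yl]-2-methylpropanoate | OC[C@@H](O)[C@@]1(C)CC[C@H]2[C@](C)(CC(=O)OC)[C@@H](C(C)(C)C(=O)OC)CC[C@]2(C)O1 | intermediate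
22 | 2-[(2R,4aS,5R,6S,8aS)-2-ethenyl-5-(2-methoxy-2-oxoethyl)-2,5,8a-trimethyl-octahydro-2H-chromen-6-yl]-2-methylpropanoyl chloride | C=C[C@@]1(C)CC[C@H]2[C@](C)(CC(=O)OC)[C@@H](C(C)(C)C(Cl)=O)CC[C@]2(C)O1 | intermediate
23 | excoecarin R1 trimethyl ester: (2R)-2-hydroxy-2-[(2R,4aS,5R,6S,8aS)-5-(2-methoxy-2-oxoethyl)-6-(1-methoxy-2-methyl-1-oxopropan-2-yl)-2,5,8a-trimethyl-octahydro-2H-chromen-2-yl]ethyl ester of acid 17 | C=C[C@@]1(C)CC[C@H]2[C@](C)(CC(=O)OC)[C@@H](C(C)(C)C(=O)OC[C@@H](O)[C@@]3(C)CC[C@H]4[C@](C)(CC(=O)OC)[C@@H](C(C)(C)C(=O)OC)CC[C@]4(C)O3)CC[C@]2(C)O1 | intermediate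
24 | excoecarin R1 | C=C[C@@]1(C)CC[C@H]2[C@](C)(CC(=O)O)[C@@H](C(C)(C)C(=O)OC[C@@H](O)[C@@]3(C)CC[C@H]4[C@](C)(CC(=O)O)[C@@H](C(C)(C)C(=O)O)CC[C@]4(C)O3)CC[C@]2(C)O1 | target

## Step count

Total step count: 13. Longest linear sequence: 12 steps (steps 1–3, then 5–13, from (R)-linalool); from verbenone it is 10 steps (4–13).

## Three steps most likely to fail

Step 6, the new electroreductive ring-opening carboxylation, may fail in several ways. The ketyl may be carboxylated directly to an α-hydroxy acid; the tertiary carbanion may be protonated to the isopropyl compound; or it may attack the neighbouring methyl ester. The fallback uses known reactions only, sets out from 12 and returns at 14. Treatment of 12 with Me3SiI and (Me3Si)2NH in CH2Cl2 at −78 → −20 °C gives the silyl-iodide ring opening that is established for nopinone-type cyclobutyl ketones. Bicarbonate work-up then gives the tertiary iodide methyl 2-[(1S,2R,6S)-6-(2-iodopropan-2-yl)-1-methyl-2-[(3R)-3-methyl-3-(trimethylsilyloxy)pent-4-en-1-yl]-3-oxocyclohexyl]acetate F1. Photo-induced atom-transfer carbonylation of the tertiary iodide (CO 45 atm, K2CO3, MeCN/H2O, xenon lamp) installs the quaternary acid, and the acid work-up of step 6 removes the silyl ether to give 14. The weak point of this fallback is the allylic silyl ether, which must survive the brief Me3SiI exposure.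

Step 5, SN2 alkylation of a hindered enolate next to a quaternary carbon with an unactivated iodide, may be too slow.

Step 12, acylation with an extremely hindered acid chloride, may stall. The fallback reverses the polarity and forms the C-15–O bond by SN2; it sets out from 21 and returns at 23. TsCl in pyridine tosylates only the primary hydroxyl to give methyl 2-[(2R,4aS,5R,6S,8aS)-2-[(1R)-1-hydroxy-2-(4-methylbenzenesulfonyloxy)ethyl]-5-(2-methoxy-2-oxoethyl)-2,5,8a-trimethyl-octahydro-2H-chromen-6-yl]-2-methylpropanoate F2. K2CO3 in MeOH closes it to methyl 2-[(2R,4aS,5R,6S,8aS)-5-(2-methoxy-2-oxoethyl)-2,5,8a-trimethyl-2-[(2R)-oxiran-2-yl]-octahydro-2H-chromen-6-yl]-2-methylpropanoate F3. The cesium carboxylate of 17 (Cs2CO3, DMF, 80 °C) opens the epoxide at the terminal C-15, a reaction insensitive to hindrance in the acid, to give 23.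

Further compounds

F1 | step 6 | methyl 2-[(1S,2R,6S)-6-(2-iodopropan-2-yl)-1-methyl-2-[(3R)-3-methyl-3-(trimethylsilyloxy)pent-4-en-1-yl]-3-oxocyclohexyl]acetate | C=C[C@@](O[Si](C)(C)C)(C)CC[C@@H]1[C@](C)(CC(=O)OC)[C@@H](C(C)(C)I)CCC1=O
F2 | step 12 | methyl 2-[(2R,4aS,5R,6S,8aS)-2-[(1R)-1-hydroxy-2-(4-methylbenzenesulfonyloxy)ethyl]-5-(2-methoxy-2-oxoethyl)-2,5,8a-trimethyl-octahydro-2H-chromen-6-yl]-2-methylpropanoate | Cc1ccc(cc1)S(=O)(=O)OC[C@@H](O)[C@@]1(C)CC[C@H]2[C@](C)(CC(=O)OC)[C@@H](C(C)(C)C(=O)OC)CC[C@]2(C)O1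
F3 | step 12 | methyl 2-[(2R,4aS,5R,6S,8aS)-5-(2-methoxy-2-oxoethyl)-2,5,8a-trimethyl-2-[(2R)-oxiran-2-yl]-octahydro-2H-chromen-6-yl]-2-methylpropanoate | [C@@H]1(CO1)[C@@]2(C)CC[C@H]3[C@](C)(CC(=O)OC)[C@@H](C(C)(C)C(=O)OC)CC[C@]3(C)O2
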